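**Retrosynthetic overview**
1. Aspergilol C (ring A cyclopentane, ring B cyclooctene, ring C cyclohexene, ring D cyclopentanol) comes from tetracyclic tertiary allylic alcohol 25 by enol triflate reduction (C10=C11), allylic transposition/C–Cl reduction (C1 methyl, C1=C2) and desilylation.
2. Ring B is closed last at C1–C2 by a proposed nickel-catalysed exo-selective reductive cyclisation of alkynyl diketone 24.
3. Ring A enters as iodoenone 16 by B-alkyl Suzuki coupling (C6–C7) and is made cis-2,3-disubstituted by CBS reduction and hydroxyl-directed hydrogenation; C9 is set by iridium-catalysed allylic alkylation.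
4. Ring C is closed by ring-closing metathesis (C10=C18) after a Sakurai–aldol three-component coupling on ring D enone 5; C18–H is set by copper hydride 1,4-reduction.
5. Ring D comes from commercial (R)-4-silyloxycyclopentenone 1. Order of ring formation: D (given), C, A (attached preformed), B.

**Assumptions and labels (one line each)**
- Atom labels used only for naming: C1 (olefinic C bearing the vinylic CH3), C2 (olefinic C in ring A), C3, C4 (ring A CH2), C5 (ring A CH–CH3), C6 (ring A/B junction CH), C7, C8 (ring B CH2), C9 (ring B CH–CH3), C10=C11 (ring C olefin, C11 = CH), C12 (C–CH3 at the C/D junction), C13 (CHOH), C14 (CH2), C15 (CH–i-Pr), C16 (C/D junction CH), C17 (ring C CH2), C18 (B/C junction CH).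
- Compounds 1, 6, 15 and all reagents are taken as commercial; centres that are later destroyed or equilibrated (C11 carbinol in 8–10, C10 in 14–20, C2 in 25–28) are left undefined in the SMILES.

**Route**

Step 1
Reactants: 1 (R)-4-(tert-butyldimethylsilyloxy)cyclopent-2-en-1-one
Product: 3 (S)-4-isopropylcyclopent-2-en-1-one, via silyloxy ketone 2 (not isolated)
Conditions: i-PrMgCl, CuBr·SMe2 (10 mol %), THF, −78 °C; H2O quench; then DBU, CH2Cl2, 0 °C
Reagents that add atoms: isopropylmagnesium chloride, CC(C)[Mg]Cl
Why: Copper-catalysed conjugate addition places the isopropyl group anti to the silyloxy group and E1cB loss of silanol then transposes the enone, so the chirality of 1 is relayed to C15.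

Step 2
Reactants: 3 (S)-4-isopropylcyclopent-2-en-1-one
Product: 4 (S)-2-iodo-4-isopropylcyclopent-2-en-1-one
Conditions: I2, pyridine, CH2Cl2, 0 °C to rt
Reagents that add atoms: iodine, II
Why: α-Iodination of the enone (pyridine addition, enolate iodination, elimination; Johnson iodination) leaves C15 untouched.

Step 3
Reactants: 4 (S)-2-iodo-4-isopropylcyclopent-2-en-1-one
Product: 5 ring D enone (S)-4-isopropyl-2-methylcyclopent-2-en-1-one
Conditions: SnMe4, Pd2(dba)3 (2.5 mol %), AsPh3, CuI (10 mol %), NMP, 50 °C
Reagents that add atoms: tetramethylstannane, C[Sn](C)(C)C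
Why: Stille coupling of the α-iodoenone under neutral conditions installs the future C12 methyl without epimerising the γ-stereocentre.

Step 4
Reactants: 5 ring D enone (S)-4-isopropyl-2-methylcyclopent-2-en-1-one; 6 2-[(trimethylsilyl)methyl]prop-2-en-1-yl acetate
Product: 8 aldol adduct (2S,3S,4S)-3-[2-(acetoxymethyl)prop-2-en-1-yl]-2-(1-hydroxyprop-2-en-1-yl)-4-isopropyl-2-methylcyclopentan-1-one, via titanium enolate 7 (not isolated)
Conditions: TiCl4, CH2Cl2, −78 °C; then acrolein, −78 to −40 °C; H2O quench
Reagents that add atoms: acrolein, C=CC=O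
Why: Hosomi–Sakurai conjugate allylation occurs anti to the C15 isopropyl group and the trichlorotitanium enolate then adds to acrolein (aldol) on the face opposite the new C16 chain, which sets C16 and the quaternary C12 (methyl cis to the C16 chain) in one three-component coupling.

Step 5
Reactants: 8 aldol adduct
Product: 9 bicyclic hydroxy ketone [(3S,3aS,7aS)-7-hydroxy-3-isopropyl-7a-methyl-1-oxo-2,3,3a,4,7,7a-hexahydro-1H-inden-5-yl]methyl acetate
Conditions: second-generation Grubbs catalyst RuCl2(=CHPh)(H2IMes)(PCy3) (5 mol %), CH2Cl2, 40 °C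
Reagents that add atoms: none
Why: Ring-closing metathesis of the vinyl carbinol with the 1,1-disubstituted olefin closes ring C as the trisubstituted C10=C18 cyclohexene with loss of ethene.

Step 6
Reactants: 9 bicyclic hydroxy ketone
Product: 10 ring C/D diol (13R alcohol cis to the C12 methyl)
Conditions: NaBH4, MeOH, −20 °C
Reagents that add atoms: none
Why: Hydride reduction of the C13 ketone from the face opposite the angular C12 methyl (the usual course for trans-hydrindan-1-ones) gives the 13R alcohol cis to that methyl.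

Step 7
Reactants: 10 ring C/D diol
Product: 11 ring C/D enone (C11 ketone conjugated to C10=C18; free 13R hydroxyl)
Conditions: MnO2, CH2Cl2, rt
Reagents that add atoms: none
Why: Manganese dioxide oxidises only the allylic C11 alcohol, which converges both carbinol epimers to one β-substituted enone.

Step 8
Reactants: 11 ring C/D enone
Product: 12 silyl-protected enone (13-O-TBS ether of 11)
Conditions: TBSOTf, 2,6-lutidine, CH2Cl2, −78 °C
Reagents that add atoms: tert-butyldimethylsilyl triflate, CC(C)(C)[Si](C)(C)OS(=O)(=O)C(F)(F)F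
Why: Silylation of the hindered secondary alcohol protects C13–OH for the base and organometallic steps that follow.

Step 9
Reactants: 12 silyl-protected enone
Product: 13 silyl enol ether (C11–OSiMe2Ph; C10=C11; C18–H cis to C16–H)
Conditions: [(Ph3P)CuH]6 (5 mol %), PhMe2SiH, toluene, rt
Reagents that add atoms: dimethylphenylsilane, C[SiH](C)c1ccccc1
Why: Copper hydride 1,4-hydrosilylation delivers hydride to C18 axially, on the face opposite the axial C12 methyl, so the C18 side chain becomes equatorial (C18–H cis to C16–H) and the C11 enolate is trapped regiospecifically as the silyl enol ether.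

Step 10
Reactants: 13 silyl enol ether
Product: 14 allylated ketone (C10 carries the (R)-but-3-en-2-yl group; C11 ketone)
Conditions: (E)-but-2-en-1-yl methyl carbonate, [Ir(cod)Cl]2 (2 mol %), Feringa-type phosphoramidite ligand O,O′-(1,1′-binaphthyl-2,2′-diyl) N,N-bis(1-phenylethyl)phosphoramidite (4 mol %, antipode giving the 9R product), CsF (0.4 equiv), ZnF2, DME, 50 °C
Reagents that add atoms: (E)-but-2-en-1-yl methyl carbonate, C/C=C/COC(=O)OC
Why: Iridium-catalysed branched-selective asymmetric allylic alkylation of the fluoride-activated silyl enol ether forms C9–C10 and sets C9 (R) under catalyst control, while the configuration at C10 is immaterial because it is equilibrated in step 15 and becomes sp2 later.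

Step 11
Reactants: 15 3-methylcyclopent-2-en-1-one
Product: 16 2-iodo-3-methylcyclopent-2-en-1-one
Conditions: I2, pyridine, CH2Cl2, rt
Reagents that add atoms: iodine, II
Why: Johnson α-iodination of the enone gives the ring A coupling partner.

Step 12
Reactants: 14 allylated ketone; 16 2-iodo-3-methylcyclopent-2-en-1-one
Product: 18 enone ketone (ring A enone joined through C6–C7), via alkylborane 17 (not isolated)
Conditions: 9-BBN, THF, rt; then 16, Pd(dppf)Cl2 (5 mol %), AsPh3, Cs2CO3, DMF/THF/H2O, rt
Reagents that add atoms: none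
Why: Anti-Markovnikov hydroboration of the terminal vinyl group and B-alkyl Suzuki–Miyaura coupling with the α-iodoenone form the C6–C7 bond and complete the C6–C9 chain.

Step 13
Reactants: 18 enone ketone
Product: 19 allylic alcohol (2S carbinol on ring A)
Conditions: (R)-2-methyl-CBS-oxazaborolidine (20 mol %), catecholborane, toluene, −78 °C
Reagents that add atoms: none
Why: Corey–Bakshi–Shibata reduction of the ring A enone (olefinic arm as the large group) gives the 2S allylic alcohol under catalyst control, while the C11 ketone, flanked by quaternary C12 and tertiary C10, is not reduced at this temperature.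

Step 14
Reactants: 19 allylic alcohol
Product: 20 cyclopentanol (ring A 2S,5S,6S; C5 methyl and C6 chain cis; both trans to C2–OH)
Conditions: [Ir(cod)(PCy3)(py)]PF6 (5 mol %), H2 (1 atm), CH2Cl2, rt
Reagents that add atoms: none
Why: Hydroxyl-directed hydrogenation of the tetrasubstituted olefin (the only C=C present) delivers both hydrogens from the face of the C2 hydroxyl, which sets C5 and C6 with the methyl group and the C7 chain cis to each other and trans to the hydroxyl.

Step 15
Reactants: 20 cyclopentanol
Product: 21 keto diol (C1 hydroxyl free; C9 substituent at C10 equatorial)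
Conditions: NaOMe (0.3 equiv), MeOH, rt
Reagents that add atoms: none
Why: Methoxide transesterification removes the acetate and at the same time equilibrates C10 to the epimer with the C9 substituent equatorial (trans to the C18 substituent, away from the axial C12 methyl).

Step 16
Reactants: 21 keto diol
Product: 22 hydroxy keto aldehyde (C1 aldehyde)
Conditions: TEMPO (10 mol %), PhI(OAc)2, CH2Cl2, rt
Reagents that add atoms: none
Why: Oxoammonium (TEMPO) oxidation is selective for the primary C1 alcohol over the secondary C2 alcohol.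

Step 17
Reactants: 22 hydroxy keto aldehyde
Product: 23 hydroxy alkynyl ketone (C18–C≡CH)
Conditions: dimethyl (1-diazo-2-oxopropyl)phosphonate, K2CO3, MeOH, 0 °C to rt
Reagents that add atoms: dimethyl (1-diazo-2-oxopropyl)phosphonate, COP(=O)(OC)C(=[N+]=[N-])C(C)=O
Why: Ohira–Bestmann (Seyferth–Gilbert) homologation turns the aldehyde into the terminal alkyne whose end carbon becomes the C1 methyl, and any epimerisation at C18 favours the desired equatorial isomer.

Step 18
Reactants: 23 hydroxy alkynyl ketone
Product: 24 alkynyl diketone (ring A C2 ketone)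
Conditions: Dess–Martin periodinane, CH2Cl2, 0 °C
Reagents that add atoms: none
Why: Dess–Martin oxidation gives the ring A ketone under mild conditions chosen to keep the epimerisable cis C6 centre intact.

Step 19
Reactants: 24 alkynyl diketone
Product: 25 tetracyclic allylic alcohol (ring B closed at C1–C2; C1=CH2; C2–OH; C11 ketone)
Conditions: Ni(cod)2 (20 mol %), IPr [1,3-bis(2,6-diisopropylphenyl)imidazol-2-ylidene] (20 mol %), Et3B (3 equiv), toluene (2 mM, slow addition of 24), 50 °C; H2O work-up
Reagents that add atoms: none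
Why: Proposed new method: zerovalent nickel with the bulky carbene couples the terminal alkyne and the ring A ketone by oxidative cyclisation to an oxanickelacyclopentene with the C–C bond at the internal alkyne carbon (exo mode, since the endo mode would need a trans-cyclononene and the neopentylic C11 ketone cannot reach the alkyne in an unstrained metallacycle), after which ethyl transfer from Et3B, β-hydride elimination and C–H reductive elimination release the 1,1-disubstituted olefin and a borinate that hydrolyses to the tertiary alcohol, closing the eight-membered ring B under neutral conditions; the closest known reaction type is the nickel-catalysed reductive alkyne–aldehyde macrocyclisation and the five- or six-ring alkynyl ketone cyclisation, not yet shown for a ketone acceptor in a medium ring.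

Step 20
Reactants: 25 tetracyclic allylic alcohol
Product: 27 enol triflate (C10=C11–OTf), via dipotassium enolate alkoxide 26 (not isolated)
Conditions: KN(SiMe3)2 (2.3 equiv), THF, −78 °C; then PhNTf2, −78 to 0 °C; H2O quench
Reagents that add atoms: N-phenylbis(trifluoromethanesulfonimide), O=S(=O)(N(c1ccccc1)S(=O)(=O)C(F)(F)F)C(F)(F)F
Why: C10 is the only enolisable position of the C11 ketone (C12 is quaternary), so enolate O-triflation is regiospecific, and the hindered tertiary alkoxide is not sulfonylated and returns as the alcohol on quench.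

Step 21
Reactants: 27 enol triflate
Product: 28 dienol (C10=C11 olefin; C1=CH2; C2–OH)
Conditions: Pd(OAc)2 (10 mol %), PPh3, HCO2H, n-Bu3N, DMF, 60 °C
Reagents that add atoms: none
Why: Palladium-catalysed formate reduction of the enol triflate (oxidative addition, formate decarboxylation to a palladium hydride, reductive elimination) gives the C10=C11 olefin without touching the unactivated tertiary allylic alcohol.

Step 22
Reactants: 28 dienol
Product: 29 allylic chloride (ClCH2–C1=C2; tetrasubstituted ring B olefin with C18 and C6 cis)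
Conditions: SOCl2, pyridine, Et2O, −20 to 0 °C
Reagents that add atoms: thionyl chloride, O=S(Cl)Cl
Why: The tertiary allylic chlorosulfite collapses with allylic transposition (SN2′/SNi′) to the primary chloride, forming the tetrasubstituted C1=C2 olefin whose geometry (C18 cis to C6, as in the target) is enforced by the eight-membered ring B.

Step 23
Reactants: 29 allylic chloride
Product: 30 silyl ether of aspergilol C
Conditions: LiBHEt3, THF, 0 °C
Reagents that add atoms: none
Why: SN2 hydride displacement of the primary allylic chloride gives the C1 methyl group.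

Step 24
Reactants: 30 silyl ether of aspergilol C
Product: 31 aspergilol C
Conditions: n-Bu4NF, THF, 50 °C
Reagents that add atoms: none
Why: Fluoride-mediated cleavage of the silyl ether liberates the C13 alcohol without affecting the skipped diene.

**Compound list**
1 | (R)-4-(tert-butyldimethylsilyloxy)cyclopent-2-en-1-one | O=C1C=C[C@H](O[Si](C)(C)C(C)(C)C)C1 | starting material
2 | silyloxy ketone, (3S,4R)-4-(tert-butyldimethylsilyloxy)-3-isopropylcyclopentan-1-one | O=C1C[C@@H](C(C)C)[C@H](O[Si](C)(C)C(C)(C)C)C1 | intermediate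
3 | (S)-4-isopropylcyclopent-2-en-1-one | O=C1C=C[C@H](C(C)C)C1 | intermediate
4 | (S)-2-iodo-4-isopropylcyclopent-2-en-1-one | O=C1C(I)=C[C@H](C(C)C)C1 | intermediate
5 | ring D enone, (S)-4-isopropyl-2-methylcyclopent-2-en-1-one | O=C1C(C)=C[C@H](C(C)C)C1 | intermediate
6 | 2-[(trimethylsilyl)methyl]prop-2-en-1-yl acetate | CC(=O)OCC(=C)C[Si](C)(C)C | starting material
7 | titanium enolate, trichlorotitanium C13 enolate of the 3,4-trans conjugate adduct of 5 and 6 | Cl[Ti](Cl)(Cl)OC1=C(C)[C@@H](CC(=C)COC(C)=O)[C@H](C(C)C)C1 | intermediate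
8 | aldol adduct, (2S,3S,4S)-3-[2-(acetoxymethyl)prop-2-en-1-yl]-2-(1-hydroxyprop-2-en-1-yl)-4-isopropyl-2-methylcyclopentan-1-one (both carbinol epimers) | O=C1C[C@@H](C(C)C)[C@H](CC(=C)COC(C)=O)[C@@]1(C)C(O)C=C | intermediate
9 | bicyclic hydroxy ketone, [(3S,3aS,7aS)-7-hydroxy-3-isopropyl-7a-methyl-1-oxo-2,3,3a,4,7,7a-hexahydro-1H-inden-5-yl]methyl acetate (C11 epimers) | O=C1C[C@@H](C(C)C)[C@@H]2CC(COC(C)=O)=CC(O)[C@@]12C | intermediate
10 | ring C/D diol, 13R alcohol of 9 with OH cis to the C12 methyl (C11 epimers) | O[C@@H]1C[C@@H](C(C)C)[C@@H]2CC(COC(C)=O)=CC(O)[C@@]12C | intermediate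
11 | ring C/D enone, C11 ketone conjugated to C10=C18, C18–CH2OAc, free 13R hydroxyl | O[C@@H]1C[C@@H](C(C)C)[C@@H]2CC(COC(C)=O)=CC(=O)[C@@]12C | intermediate
12 | silyl-protected enone, 13-O-TBS ether of 11 | CC(C)(C)[Si](C)(C)O[C@@H]1C[C@@H](C(C)C)[C@@H]2CC(COC(C)=O)=CC(=O)[C@@]12C | intermediate
13 | silyl enol ether, C11–OSiMe2Ph with C10=C11, C18–H cis to C16–H | CC(C)(C)[Si](C)(C)O[C@@H]1C[C@@H](C(C)C)[C@@H]2C[C@H](COC(C)=O)C=C(O[Si](C)(C)c3ccccc3)[C@@]12C | intermediate
14 | allylated ketone, C10 bearing the (R)-but-3-en-2-yl group, C11 ketone (C10 epimers) | CC(C)(C)[Si](C)(C)O[C@@H]1C[C@@H](C(C)C)[C@@H]2C[C@H](COC(C)=O)C([C@H](C)C=C)C(=O)[C@@]12C | intermediate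
15 | 3-methylcyclopent-2-en-1-one | O=C1CCC(C)=C1 | starting material
16 | 2-iodo-3-methylcyclopent-2-en-1-one | O=C1CCC(C)=C1I | intermediate
17 | alkylborane, B-alkyl-9-borabicyclo[3.3.1]nonane from 14 with boron on C7 | CC(C)(C)[Si](C)(C)O[C@@H]1C[C@@H](C(C)C)[C@@H]2C[C@H](COC(C)=O)C([C@H](C)CCB3C4CCCC3CCC4)C(=O)[C@@]12C | intermediate
18 | enone ketone, ring A 3-methylcyclopent-2-en-1-one joined at C6 to C7 | CC(C)(C)[Si](C)(C)O[C@@H]1C[C@@H](C(C)C)[C@@H]2C[C@H](COC(C)=O)C([C@H](C)CCC3=C(C)CCC3=O)C(=O)[C@@]12C | intermediate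
19 | allylic alcohol, 2S carbinol on ring A | CC(C)(C)[Si](C)(C)O[C@@H]1C[C@@H](C(C)C)[C@@H]2C[C@H](COC(C)=O)C([C@H](C)CCC3=C(C)CC[C@@H]3O)C(=O)[C@@]12C | intermediate
20 | cyclopentanol, ring A 2S,5S,6S with C5 methyl and C6 chain cis and both trans to C2–OH | CC(C)(C)[Si](C)(C)O[C@@H]1C[C@@H](C(C)C)[C@@H]2C[C@H](COC(C)=O)C([C@H](C)CC[C@H]3[C@@H](C)CC[C@@H]3O)C(=O)[C@@]12C | intermediate
21 | keto diol, C1–OH free, C9 substituent on C10 equatorial (trans to the C18 substituent) | CC(C)(C)[Si](C)(C)O[C@@H]1C[C@@H](C(C)C)[C@@H]2C[C@H](CO)[C@@H]([C@H](C)CC[C@H]3[C@@H](C)CC[C@@H]3O)C(=O)[C@@]12C | intermediate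
22 | hydroxy keto aldehyde, C1 aldehyde on C18 | CC(C)(C)[Si](C)(C)O[C@@H]1C[C@@H](C(C)C)[C@@H]2C[C@H](C=O)[C@@H]([C@H](C)CC[C@H]3[C@@H](C)CC[C@@H]3O)C(=O)[C@@]12C | intermediate
23 | hydroxy alkynyl ketone, C18–C≡CH | CC(C)(C)[Si](C)(C)O[C@@H]1C[C@@H](C(C)C)[C@@H]2C[C@H](C#C)[C@@H]([C@H](C)CC[C@H]3[C@@H](C)CC[C@@H]3O)C(=O)[C@@]12C | intermediate
24 | alkynyl diketone, ring A C2 ketone with cis C5 methyl and C6 chain | CC(C)(C)[Si](C)(C)O[C@@H]1C[C@@H](C(C)C)[C@@H]2C[C@H](C#C)[C@@H]([C@H](C)CC[C@H]3[C@@H](C)CCC3=O)C(=O)[C@@]12C | intermediate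
25 | tetracyclic allylic alcohol, ring B closed at C1–C2, exocyclic C1=CH2, tertiary C2–OH, C11 ketone | C=C1C2(O)CC[C@H](C)[C@@H]2CC[C@@H](C)[C@H]2C(=O)[C@@]3(C)[C@H](O[Si](C)(C)C(C)(C)C)C[C@@H](C(C)C)[C@@H]3C[C@@H]21 | intermediate
26 | dipotassium enolate alkoxide of 25 (C11 enolate, C2 alkoxide) | [K+].[K+].C=C1C2([O-])CC[C@H](C)[C@@H]2CC[C@@H](C)C2=C([O-])[C@@]3(C)[C@H](O[Si](C)(C)C(C)(C)C)C[C@@H](C(C)C)[C@@H]3C[C@@H]21 | intermediate
27 | enol triflate, C10=C11–OSO2CF3 | C=C1C2(O)CC[C@H](C)[C@@H]2CC[C@@H](C)C2=C(OS(=O)(=O)C(F)(F)F)[C@@]3(C)[C@H](O[Si](C)(C)C(C)(C)C)C[C@@H](C(C)C)[C@@H]3C[C@@H]21 | intermediate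
28 | dienol, C10=C11 olefin, C1=CH2, tertiary C2–OH | C=C1C2(O)CC[C@H](C)[C@@H]2CC[C@@H](C)C2=C[C@@]3(C)[C@H](O[Si](C)(C)C(C)(C)C)C[C@@H](C(C)C)[C@@H]3C[C@@H]21 | intermediate
29 | allylic chloride, ClCH2 on C1 of the tetrasubstituted C1=C2 olefin (C18 and C6 cis, the geometry of the target) | ClC/C1=C2\CC[C@H](C)[C@@H]2CC[C@@H](C)C2=C[C@@]3(C)[C@H](O[Si](C)(C)C(C)(C)C)C[C@@H](C(C)C)[C@@H]3C[C@@H]21 | intermediate
30 | silyl ether of aspergilol C (13-O-TBS) | C/C1=C2\CC[C@H](C)[C@@H]2CC[C@@H](C)C2=C[C@@]3(C)[C@H](O[Si](C)(C)C(C)(C)C)C[C@@H](C(C)C)[C@@H]3C[C@@H]21 | intermediate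
31 | aspergilol C (5S,6S,9R,12S,13R,15S,16S,18S by the labels above; C1=C2 Z) | C/C1=C2\CC[C@H](C)[C@@H]2CC[C@@H](C)C2=C[C@@]3(C)[C@H](O)C[C@@H](C(C)C)[C@@H]3C[C@@H]21 | target

**Totals**
- Total step count: 24.
- Longest linear sequence: 23 steps (1 to 31 through steps 1–10 and 12–24; step 11 is the one-step side branch to 16).

**Three steps most likely to fail, each with a fallback**

Step 4 (Sakurai–aldol three-component coupling). The trichlorotitanium enolate may not add cleanly to acrolein at the hindered, fully substituted C12. The fallback sets out from 5 and comes back at 8. The Hosomi–Sakurai allylation of 5 with 6 (TiCl4, CH2Cl2, −78 °C) is run alone and quenched with water to isolate the conjugate adduct ketone F1. Treatment with Me3SiCl, NaI and Et3N in MeCN gives the more substituted trimethylsilyl enol ether F2. A Mukaiyama aldol addition of F2 to acrolein (BF3·OEt2, CH2Cl2, −78 °C) then builds the quaternary C12 on the face opposite the C16 chain and gives 8.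

Step 10 (iridium-catalysed allylic alkylation). The silyl enol ether is hindered and a crotyl electrophile can erode branched selectivity and enantioselectivity. The fallback sets out from 13 and comes back at 18, bypassing 14 and 17. An organocatalytic Mukaiyama–Michael addition of 13 to (E)-crotonaldehyde under iminium activation by a chiral imidazolidinone salt sets C9 and gives the keto aldehyde F3. NaBH4 at −78 °C reduces only the aldehyde to the primary alcohol F4. I2, PPh3 and imidazole convert it into the primary iodide F5. Zinc insertion (Zn, LiCl, THF) gives the alkylzinc iodide F6, and Negishi coupling of F6 with 16 (Pd(OAc)2, SPhos, THF) delivers 18.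

Step 19 (the proposed nickel-catalysed alkyne–ketone cyclisation). Medium-ring strain and the low electrophilicity of the ketone may stop the oxidative cyclisation, or hydrometalation of the alkyne may compete. The fallback uses known chemistry, sets out from 24 and comes back at 25. Markovnikov hydroiodination of the terminal alkyne (NaI, Me3SiCl, H2O, MeCN, 0 °C) gives the 2-iodoalkene F7. An intramolecular Nozaki–Hiyama–Kishi reaction (CrCl2, NiCl2 (2 mol %), DMSO, high dilution, rt) then adds the alkenylchromium species to the ring A ketone and gives 25.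

**Further compounds**
F1 | step 4 | conjugate adduct ketone, (3S,4S)-3-[2-(acetoxymethyl)prop-2-en-1-yl]-4-isopropyl-2-methylcyclopentan-1-one (C12 epimers) | O=C1C[C@@H](C(C)C)[C@H](CC(=C)COC(C)=O)C1C
F2 | step 4 | trimethylsilyl enol ether of F1 (C12=C13–OSiMe3) | C[Si](C)(C)OC1=C(C)[C@@H](CC(=C)COC(C)=O)[C@H](C(C)C)C1
F3 | step 10 | keto aldehyde, C10 bearing the (R)-4-oxobutan-2-yl group | CC(C)(C)[Si](C)(C)O[C@@H]1C[C@@H](C(C)C)[C@@H]2C[C@H](COC(C)=O)C([C@H](C)CC=O)C(=O)[C@@]12C
F4 | step 10 | primary alcohol, C7–OH | CC(C)(C)[Si](C)(C)O[C@@H]1C[C@@H](C(C)C)[C@@H]2C[C@H](COC(C)=O)C([C@H](C)CCO)C(=O)[C@@]12C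
F5 | step 10 | primary iodide, C7–I | CC(C)(C)[Si](C)(C)O[C@@H]1C[C@@H](C(C)C)[C@@H]2C[C@H](COC(C)=O)C([C@H](C)CCI)C(=O)[C@@]12C
F6 | step 10 | alkylzinc iodide, C7–ZnI | CC(C)(C)[Si](C)(C)O[C@@H]1C[C@@H](C(C)C)[C@@H]2C[C@H](COC(C)=O)C([C@H](C)CC[Zn]I)C(=O)[C@@]12C
F7 | step 19 | 2-iodoalkene, C18–C(I)=CH2 | CC(C)(C)[Si](C)(C)O[C@@H]1C[C@@H](C(C)C)[C@@H]2C[C@H](C(I)=C)[C@@H]([C@H](C)CC[C@H]3[C@@H](C)CCC3=O)C(=O)[C@@]12C
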